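Ring D, the 1,3-linked ring without further substituents, carries only the ether oxygen to ring C and the CH2CH2 bridge to ring A, on ring carbons separated by one CH. This 1,3-pattern is that of a 2-aryloxy-4-alkylbuta-1,3-diene, so ring D is cut back to such a diene and the 19-membered ring is closed by enyne metathesis. The precursor is an open A–O–B–CH2CH2–C chain ending in an ethynyl ether on ring C (phenol as benzyl ether) and a but-3-enyl group on ring A. In one operation the metathesis forms both diene C=C bonds and the macrocycle; Diels–Alder aromatisation with an acetylene equivalent and debenzylation then finish ring D and the target.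

Key step: step 10

Ring letters: A is the methoxy-bearing ring, B the 1,4-disubstituted ring, C the ring with the free OH, D the unsubstituted 1,3-linked ring. The target is C29H26O4 and has no stereocentre.

Remark: stilbene 8 is carried as an E/Z mixture because its double bond is saturated in the next step; 22 and 23 are transient mixtures of regio-, stereo- and double-bond isomers that all converge on 24, and one representative of each is drawn; metal phenolates formed from numbered phenols under basic conditions are regarded as the same numbered compound.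

Design note: the terminal ynol ether 17 is unmasked from the storable dichlorovinyl ether 14 only in the step before the metathesis, and the metathesis is run in two phases (ethylene, then argon sparge) so that diene formation precedes ring closure.

Step 1
Reactants: 1 3-hydroxy-4-methoxybenzyl alcohol; 2 4-fluorobenzaldehyde
Product: 3 4-[5-(hydroxymethyl)-2-methoxyphenoxy]benzaldehyde
Conditions: K2CO3, DMF, 110 °C
Reagents that add atoms: none
Why: Nucleophilic aromatic substitution, in which the phenoxide of 1 (far more nucleophilic under carbonate than the benzylic alcohol) displaces the fluoride activated by the para formyl group of 2.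

Step 2
Reactants: 4 4-(benzyloxy)-3-hydroxybenzaldehyde
Product: 5 2-(benzyloxy)-5-(hydroxymethyl)phenol
Conditions: NaBH4, MeOH, 0 °C
Reagents that add atoms: none
Why: Hydride reduction of an aryl aldehyde with NaBH4 is fast and leaves the benzyl ether and the phenol untouched.

Step 3
Reactants: 5 2-(benzyloxy)-5-(hydroxymethyl)phenol
Product: 6 [4-(benzyloxy)-3-hydroxybenzyl]triphenylphosphonium bromide
Conditions: PPh3·HBr, MeCN, reflux
Reagents that add atoms: triphenylphosphine hydrobromide, [Br-].[PH+](c1ccccc1)(c1ccccc1)c1ccccc1
Why: Acid-promoted ionisation of the para-alkoxybenzylic alcohol and capture by PPh3 gives the salt directly (phosphonium salt formation from a benzylic alcohol), the free phenol and the aryl benzyl ether being inert to this weak acid.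

Step 4
Reactants: 6 [4-(benzyloxy)-3-hydroxybenzyl]triphenylphosphonium bromide; 3 4-[5-(hydroxymethyl)-2-methoxyphenoxy]benzaldehyde
Product: 8 2-(benzyloxy)-5-(2-{4-[5-(hydroxymethyl)-2-methoxyphenoxy]phenyl}ethenyl)phenol (E/Z mixture), via potassium phenolate ylide 7 (not isolated)
Conditions: KOtBu (2.2 equiv), THF, 0 °C to rt; then 1 M HCl
Reagents that add atoms: none
Why: Wittig olefination in which two equivalents of base form the phenolate ylide 7, which condenses with the aryl aldehyde of 3 while the benzylic alcohol is too weakly acidic to quench a semi-stabilised ylide; the alkene geometry is of no consequence.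

Step 5
Reactants: 8 2-(benzyloxy)-5-(2-{4-[5-(hydroxymethyl)-2-methoxyphenoxy]phenyl}ethenyl)phenol
Product: 9 2-(benzyloxy)-5-(2-{4-[5-(hydroxymethyl)-2-methoxyphenoxy]phenyl}ethyl)phenol
Conditions: TsNHNH2, NaOAc, DME/H2O, reflux
Reagents that add atoms: none
Why: Diimide reduction, in which HN=NH generated from the sulfonyl hydrazide transfers H2 to the stilbene C=C in a concerted way and cannot hydrogenolyse the benzyl ether or the diaryl ether.

Step 6
Reactants: 9 2-(benzyloxy)-5-(2-{4-[5-(hydroxymethyl)-2-methoxyphenoxy]phenyl}ethyl)phenol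
Product: 10 2-(benzyloxy)-5-(2-{4-[5-(bromomethyl)-2-methoxyphenoxy]phenyl}ethyl)phenol
Conditions: CBr4, PPh3, CH2Cl2, 0 °C
Reagents that add atoms: carbon tetrabromide, BrC(Br)(Br)Br
Why: Appel bromination converts the primary benzylic alcohol into the bromide under neutral conditions, whereas the phenol, whose aryl C–O bond cannot be substituted, is returned unchanged; the bromide is used without storage.

Step 7
Reactants: 10 2-(benzyloxy)-5-(2-{4-[5-(bromomethyl)-2-methoxyphenoxy]phenyl}ethyl)phenol; 11 allylmagnesium bromide
Product: 12 2-(benzyloxy)-5-(2-{4-[5-(but-3-en-1-yl)-2-methoxyphenoxy]phenyl}ethyl)phenol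
Conditions: allylMgBr (3 equiv), THF, 0 °C; then aq. NH4Cl
Reagents that add atoms: allylmagnesium bromide, C=CC[Mg]Br
Why: The first equivalent of the Grignard reagent only forms the inert magnesium phenolate, and further reagent displaces the reactive para-methoxybenzylic bromide (coupling of an allyl Grignard reagent with a benzylic halide) to give the but-3-enyl chain.

Step 8
Reactants: 12 2-(benzyloxy)-5-(2-{4-[5-(but-3-en-1-yl)-2-methoxyphenoxy]phenyl}ethyl)phenol; 13 trichloroethylene
Product: 14 1-(benzyloxy)-2-{[(E)-1,2-dichloroethenyl]oxy}-4-(2-{4-[5-(but-3-en-1-yl)-2-methoxyphenoxy]phenyl}ethyl)benzene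
Conditions: trichloroethylene, K2CO3, DMF, 70 °C
Reagents that add atoms: trichloroethylene, ClC=C(Cl)Cl
Why: K2CO3 converts trichloroethylene into dichloroacetylene, to which the phenoxide adds in anti fashion (nucleophilic O-vinylation of a phenol) to give the E-1,2-dichlorovinyl ether, a stable masked ethynyl ether; the terminal alkene and the ethers are inert.

Step 9
Reactants: 14 1-(benzyloxy)-2-{[(E)-1,2-dichloroethenyl]oxy}-4-(2-{4-[5-(but-3-en-1-yl)-2-methoxyphenoxy]phenyl}ethyl)benzene
Product: 17 1-(benzyloxy)-2-(ethynyloxy)-4-(2-{4-[5-(but-3-en-1-yl)-2-methoxyphenoxy]phenyl}ethyl)benzene, via chloroethynyl ether 15 (not isolated), via lithium acetylide 16 (not isolated)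
Conditions: n-BuLi (2.5 equiv), THF, −78 to −40 °C; then MeOH, −78 °C; quick filtration through Et3N-deactivated silica, used at once
Reagents that add atoms: none
Why: n-BuLi removes the vinylic proton with loss of chloride to give chloroalkyne 15, chlorine–lithium exchange gives acetylide 16, and cold protonation frees the terminal ynol ether (dehydrohalogenation and halogen–metal exchange route to alkynyl ethers), which is made last because aryl ethynyl ethers do not store well.

Step 10
Reactants: 17 1-(benzyloxy)-2-(ethynyloxy)-4-(2-{4-[5-(but-3-en-1-yl)-2-methoxyphenoxy]phenyl}ethyl)benzene; 18 ethylene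
Product: 20 macrocyclic 2-aryloxy-1,3-diene (19-membered ring with E ring alkene and exocyclic methylene), via 2-aryloxybutadiene 19 (not isolated)
Conditions: (H2IMes)(PCy3)Cl2Ru=CHPh (second-generation Grubbs catalyst, 10 mol%), ethylene (1 atm), PhMe (1 mM), 40 °C; then Ar sparge, 70 °C
Reagents that add atoms: ethylene, C=C
Why: The ruthenium methylidene formed under ethylene adds to the electron-rich C≡C bond of 17, and the resulting aryloxy-substituted vinylcarbene is turned over by ethylene to give 2-aryloxybutadiene 19, whose monosubstituted vinyl group then undergoes ring-closing olefin metathesis with the but-3-enyl alkene once ethylene is swept out, releasing ethylene. The closest known reaction type is macrocyclic ring-closing enyne metathesis under ethylene, which delivers 1,3-disubstituted dienes, together with enyne metathesis of alkynyl ethers. The single new ring is 19-membered and closes in the endo mode, with C2, C3 and C4 of the diene inside the ring and C1 as an exocyclic methylene. No stereocentre is created; the ring alkene should be E because a large, unstrained ring lets the reversible metathesis settle on the more stable conjugated E-diene. The step needs the 1,3- and not the 1,2-disubstituted diene, which ethylene secures by routing every molecule through 19, and ring closure over oligomerisation, which the 1 mM concentration and the inertness of the hindered 1,1-disubstituted aryloxy alkene secure.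

Step 11
Reactants: 20 macrocyclic 2-aryloxy-1,3-diene; 21 phenyl vinyl sulfoxide
Product: 24 O-benzyl ether of the target (macrocycle with aromatic ring D), via sulfoxide cycloadduct 22 (not isolated), via cyclohexadiene 23 (not isolated)
Conditions: phenyl vinyl sulfoxide (3 equiv), PhMe, 110 °C; then DDQ (1.2 equiv), rt
Reagents that add atoms: phenyl vinyl sulfoxide, C=CS(=O)c1ccccc1
Why: Diels–Alder reaction of the electron-rich diene (the E alkene allows the s-cis form) with the vinyl sulfoxide as an acetylene equivalent, thermal syn-elimination of PhSOH and DDQ dehydrogenation of the cyclohexadiene build ring D; regio- and stereochemistry are irrelevant because sulfur and all sp3 ring carbons are lost on aromatisation.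

Step 12
Reactants: 24 O-benzyl ether of the target
Product: 25 target CNP0132125.0
Conditions: H2 (1 atm), 10% Pd/C, EtOAc/EtOH, rt
Reagents that add atoms: none
Why: Hydrogenolysis of the aryl benzyl ether over Pd/C frees the ring C phenol, and the diaryl ethers, the methyl ether and the bibenzyl bridges are stable to these conditions.

Compound list
1 | 3-hydroxy-4-methoxybenzyl alcohol | COc1ccc(CO)cc1O | starting material
2 | 4-fluorobenzaldehyde | O=Cc1ccc(F)cc1 | starting material
3 | 4-[5-(hydroxymethyl)-2-methoxyphenoxy]benzaldehyde | COc1ccc(CO)cc1Oc1ccc(C=O)cc1 | intermediate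
4 | 4-(benzyloxy)-3-hydroxybenzaldehyde | O=Cc1ccc(OCc2ccccc2)c(O)c1 | starting material
5 | 2-(benzyloxy)-5-(hydroxymethyl)phenol | OCc1ccc(OCc2ccccc2)c(O)c1 | intermediate
6 | [4-(benzyloxy)-3-hydroxybenzyl]triphenylphosphonium bromide | [Br-].Oc1cc(C[P+](c2ccccc2)(c2ccccc2)c2ccccc2)ccc1OCc1ccccc1 | intermediate
7 | potassium 2-(benzyloxy)-5-[(triphenylphosphoranylidene)methyl]phenolate (not isolated) | [K+].[O-]c1cc(C=P(c2ccccc2)(c2ccccc2)c2ccccc2)ccc1OCc1ccccc1 | intermediate
8 | 2-(benzyloxy)-5-(2-{4-[5-(hydroxymethyl)-2-methoxyphenoxy]phenyl}ethenyl)phenol, E/Z mixture | COc1ccc(CO)cc1Oc1ccc(C=Cc2ccc(OCc3ccccc3)c(O)c2)cc1 | intermediate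
9 | 2-(benzyloxy)-5-(2-{4-[5-(hydroxymethyl)-2-methoxyphenoxy]phenyl}ethyl)phenol | COc1ccc(CO)cc1Oc1ccc(CCc2ccc(OCc3ccccc3)c(O)c2)cc1 | intermediate
10 | 2-(benzyloxy)-5-(2-{4-[5-(bromomethyl)-2-methoxyphenoxy]phenyl}ethyl)phenol | COc1ccc(CBr)cc1Oc1ccc(CCc2ccc(OCc3ccccc3)c(O)c2)cc1 | intermediate
11 | allylmagnesium bromide | C=CC[Mg]Br | starting material
12 | 2-(benzyloxy)-5-(2-{4-[5-(but-3-en-1-yl)-2-methoxyphenoxy]phenyl}ethyl)phenol | COc1ccc(CCC=C)cc1Oc1ccc(CCc2ccc(OCc3ccccc3)c(O)c2)cc1 | intermediate
13 | trichloroethylene | ClC=C(Cl)Cl | starting material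
14 | 1-(benzyloxy)-2-{[(E)-1,2-dichloroethenyl]oxy}-4-(2-{4-[5-(but-3-en-1-yl)-2-methoxyphenoxy]phenyl}ethyl)benzene | Cl/C=C(Cl)\Oc1cc(CCc2ccc(Oc3cc(CCC=C)ccc3OC)cc2)ccc1OCc1ccccc1 | intermediate
15 | chloroethynyl ether corresponding to 14 (not isolated) | ClC#COc1cc(CCc2ccc(Oc3cc(CCC=C)ccc3OC)cc2)ccc1OCc1ccccc1 | intermediate
16 | lithium acetylide of 17 (not isolated) | [Li]C#COc1cc(CCc2ccc(Oc3cc(CCC=C)ccc3OC)cc2)ccc1OCc1ccccc1 | intermediate
17 | 1-(benzyloxy)-2-(ethynyloxy)-4-(2-{4-[5-(but-3-en-1-yl)-2-methoxyphenoxy]phenyl}ethyl)benzene (metathesis precursor) | C#COc1cc(CCc2ccc(Oc3cc(CCC=C)ccc3OC)cc2)ccc1OCc1ccccc1 | intermediate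
18 | ethylene | C=C | starting material
19 | buta-1,3-dien-2-yl ether formed from 17 and ethylene (not isolated) | C=CC(=C)Oc1cc(CCc2ccc(Oc3cc(CCC=C)ccc3OC)cc2)ccc1OCc1ccccc1 | intermediate
20 | macrocyclic 2-aryloxy-1,3-diene, 19-membered ring, E ring alkene, exocyclic methylene | C=C1/C=C/CCc2ccc(OC)c(c2)Oc2ccc(cc2)CCc2ccc(OCc3ccccc3)c(c2)O1 | intermediate
21 | phenyl vinyl sulfoxide (racemic) | C=CS(=O)c1ccccc1 | starting material
22 | sulfoxide cycloadduct, ring D as 1-aryloxy-3-alkyl-4-(phenylsulfinyl)cyclohexene, isomer mixture (not isolated) | COc1ccc2cc1Oc1ccc(cc1)CCc1ccc(OCc3ccccc3)c(c1)OC1=CC(CC2)C(S(=O)c3ccccc3)CC1 | intermediate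
23 | cyclohexadiene, ring D as 1-aryloxy-3-alkylcyclohexa-1,4-diene, racemic, drawn as the 1,4-diene (not isolated) | COc1ccc2cc1Oc1ccc(cc1)CCc1ccc(OCc3ccccc3)c(c1)OC1=CC(CC2)C=CC1 | intermediate
24 | O-benzyl ether of the target | COc1ccc2cc1Oc1ccc(cc1)CCc1ccc(OCc3ccccc3)c(c1)Oc1cccc(c1)CC2 | intermediate
25 | CNP0132125.0 | COc1ccc2cc1Oc1ccc(cc1)CCc1ccc(O)c(c1)Oc1cccc(c1)CC2 | target

Total step count: 12 steps.
Longest linear sequence: 11 steps (from 4 through steps 2 to 12); the branch from 1 and 2 joins at step 4.

Steps most likely to fail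

Step 10. What may go wrong is stalling of the catalyst on the aryloxy-substituted carbene, or oligomerisation in place of ring closure. The fallback gives up the metathesis and closes the macrocycle by a classical intramolecular Wittig reaction with ring D brought in intact. It sets out from 9. Ullmann coupling of the ring C phenol with 3-bromobenzaldehyde (CuI (copper iodide), N,N-dimethylglycine, Cs2CO3, dioxane, 90 °C) should give 3-[2-(benzyloxy)-5-(2-{4-[5-(hydroxymethyl)-2-methoxyphenoxy]phenyl}ethyl)phenoxy]benzaldehyde F1. PPh3·HBr in refluxing MeCN converts its ring A benzylic alcohol into the formyl phosphonium bromide F2. Slow addition of this salt to NaOMe in CH2Cl2/MeOH at high dilution closes the ring to the macrocyclic stilbene F3 (E/Z mixture). Diimide reduction (TsNHNH2, NaOAc, DME/H2O, reflux) then gives 24, where the route is rejoined before step 12.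

Step 9. What may go wrong is hydration or oligomerisation of the terminal aryl ynol ether during work-up and isolation. The fallback isolates the alkyne in a capped form. It sets out from 14: the same lithiation is quenched with Me3SiCl in place of methanol to give the C-silylated alkynyl ether F4, which should tolerate chromatography and storage. The silyl group is removed (K2CO3 cat., MeOH/THF, 0 °C) immediately before the metathesis, and the filtered, solvent-exchanged solution of 17 is used directly, so the route is rejoined at 17.

Step 11. What may go wrong is slow cycloaddition of the only moderately reactive vinyl sulfoxide, which would leave the diene time to polymerise or isomerise at 110 °C. The fallback uses a much more reactive acetylene equivalent and a reductive instead of a thermal unmasking. It sets out from 20: (E)-1,2-bis(phenylsulfonyl)ethylene in toluene at 80 °C should give the trans-bis(phenylsulfonyl) cycloadduct F5. Reductive elimination with sodium amalgam Na(Hg) and Na2HPO4 in MeOH/THF at −20 °C gives the cyclohexa-1,4-diene 23, and DDQ as in step 11 leads back to 24.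

Further compounds
F1 | step 10 | 3-[2-(benzyloxy)-5-(2-{4-[5-(hydroxymethyl)-2-methoxyphenoxy]phenyl}ethyl)phenoxy]benzaldehyde | COc1ccc(CO)cc1Oc1ccc(CCc2ccc(OCc3ccccc3)c(Oc3cccc(C=O)c3)c2)cc1
F2 | step 10 | formyl phosphonium bromide (ring A CH2PPh3+ in place of CH2OH of F1) | [Br-].COc1ccc(C[P+](c2ccccc2)(c2ccccc2)c2ccccc2)cc1Oc1ccc(CCc2ccc(OCc3ccccc3)c(Oc3cccc(C=O)c3)c2)cc1
F3 | step 10 | macrocyclic stilbene (ring D–CH=CH–ring A, E/Z mixture) | COc1ccc2cc1Oc1ccc(cc1)CCc1ccc(OCc3ccccc3)c(c1)Oc1cccc(c1)C=C2
F4 | step 9 | (trimethylsilyl)ethynyl ether corresponding to 17 | C[Si](C)(C)C#COc1cc(CCc2ccc(Oc3cc(CCC=C)ccc3OC)cc2)ccc1OCc1ccccc1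
F5 | step 11 | trans-bis(phenylsulfonyl) cycloadduct of 20 (racemic, mixture of epimers at the alkyl-bearing ring carbon) | COc1ccc2cc1Oc1ccc(cc1)CCc1ccc(OCc3ccccc3)c(c1)OC1=CC(CC2)C(S(=O)(=O)c3ccccc3)C(S(=O)(=O)c3ccccc3)C1
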